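**Retrosynthetic overview**
1. Target 34 ⇐ diketone 31 (C5=O, C11=O) by double methylenation, O2‑desilylation and C11(20) epoxidation (last ring: spiro‑epoxide).
2. 31 ⇐ alkynyl oxepane acetal 29 by an oxidative gold‑carbene/oxonium‑ylide Stevens [1,2]‑shift: the seven‑membered acetal expands to the 4,8‑ether‑bridged cyclodecane (C3–C4 bond; oxane and ten‑membered ring form together).
3. 29 ⇐ triol lactone 16 by lactone transposition (C7 → C19), anti‑chloropropargylation at C7 (sets C6, C7), acetylation and lactol closure of O8 onto C3 (oxepane).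
4. 16 ⇐ aldehyde 10 + hydroxy lactone 14 by aldol (C8–C9; sets C8, C9; C17 from asymmetric hydrogenation).
5. 10 ⇐ o‑cresol via quinone monoketal 3, asymmetric conjugate addition/aldol (C10, C1, C2) and L‑Selectride (C14). Ring order: cyclohexane → γ‑lactone → oxepane → oxane + cyclodecane (ring expansion) → epoxide.

Assumption: briarane numbering (C1–C20) is used for locants in all intermediates, the SMILES are authoritative for configuration, and the catalyst/ligand enantiomers named are those taken to give the drawn configuration (the antipode is used if the sense of induction is opposite).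

**Route**

Step 1
Reactants: 1 o‑cresol
Product: 2 4,4‑dimethoxy‑2‑methylcyclohexa‑2,5‑dien‑1‑one
Conditions: PhI(OAc)2 (2.1 equiv), MeOH, 0 °C to rt
Reagents that add atoms: methanol, CO
Why: PIDA oxidative dearomatisation of a para‑unsubstituted phenol in methanol gives the p‑quinone monoketal, which masks C11 as a ketal and provides the 2‑methyl enone.

Step 2
Reactants: 2 dienone ketal
Product: 3 4,4‑dimethoxy‑2‑methylcyclohex‑2‑en‑1‑one
Conditions: H2 (1 atm), RhCl(PPh3)3 (5 mol %), benzene, rt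
Reagents that add atoms: none
Why: Wilkinson hydrogenation reduces the disubstituted enone C=C much faster than the methyl‑bearing trisubstituted one, leaving a single enone.

Step 3
Reactants: 3 enone ketal; 4 (2‑methylprop‑1‑en‑1‑yl)magnesium bromide; 5 acrolein
Product: 8 (2S,3R)-2-[(1S)-1-(tert-butyldimethylsilyloxy)prop-2-en-1-yl]-4,4-dimethoxy-2-methyl-3-(2-methylprop-1-en-1-yl)cyclohexan-1-one, via magnesium enolate 6 (not isolated), via magnesium aldolate 7 (not isolated)
Conditions: 4 (1.3 equiv), CuBr·SMe2 (5 mol %), (R,S)‑Josiphos (6 mol %), t‑BuOMe, −78 °C; then 5, −78 °C; then TBSOTf, −78 to −20 °C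
Reagents that add atoms: tert‑butyldimethylsilyl triflate, CC(C)(C)[Si](C)(C)OS(=O)(=O)C(F)(F)F
Why: Cu‑catalysed asymmetric conjugate addition sets C10 under ligand control, the magnesium enolate then adds to acrolein anti to the new C10 group through a Zimmerman–Traxler aldol (C1 quaternary trans to C10; enolate methyl syn to the new hydroxyl, setting C2), and in‑flask silylation blocks retro‑aldol.

Step 4
Reactants: 8 silyl ether ketone
Product: 9 (1S,2R,3R)-2-[(1S)-1-(tert-butyldimethylsilyloxy)prop-2-en-1-yl]-4,4-dimethoxy-2-methyl-3-(2-methylprop-1-en-1-yl)cyclohexan-1-ol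
Conditions: L‑Selectride (1.5 equiv), THF, −78 °C; H2O
Reagents that add atoms: none
Why: The bulky hydride attacks the 2,2‑disubstituted cyclohexanone equatorially (as in Selectride reductions of 4,4‑dimethyl‑3‑ketones), giving the axial C14 alcohol trans to the C1 methyl.

Step 5
Reactants: 9 cyclohexanol
Product: 10 C9 aldehyde (9 with the 2‑methylpropenyl group cleaved to CHO; other centres unchanged)
Conditions: O3, CH2Cl2, −78 °C (Sudan III end point); PPh3
Reagents that add atoms: ozone, [O-][O+]=O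
Why: Ozonolysis cleaves the electron‑rich trisubstituted alkene far faster than the hindered vinyl group deactivated by its allylic silyloxy substituent, so C9 is unveiled while C3 stays masked.

Step 6
Reactants: 11 4‑methylfuran‑2(5H)‑one
Product: 12 (R)-4-methyldihydrofuran-2(3H)-one
Conditions: H2 (50 atm), Ru(OAc)2[(S)‑BINAP] (0.5 mol %), MeOH/CH2Cl2, 50 °C
Reagents that add atoms: none
Why: Ru–BINAP asymmetric hydrogenation of the butenolide C=C sets the C17 methyl stereocentre.

Step 7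
Reactants: 12 (R)‑β‑methyl‑γ‑butyrolactone
Product: 14 (3R,4S)-3-hydroxy-4-methyldihydrofuran-2(3H)-one, via lithium enolate 13 (not isolated)
Conditions: LiHMDS, THF, −78 °C; then 2‑(phenylsulfonyl)‑3‑phenyloxaziridine; H2O
Reagents that add atoms: 2‑(phenylsulfonyl)‑3‑phenyloxaziridine, O=S(=O)(c1ccccc1)N1OC1c1ccccc1
Why: Davis enolate hydroxylation occurs trans to the β‑methyl group; this carbinol centre is re‑enolised in step 8, so only the oxygen matters.

Step 8
Reactants: 14 hydroxy lactone; 10 C9 aldehyde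
Product: 16 C8–C9 aldol triol lactone (8‑OH cis to the C17 methyl; 8,9‑syn diol; 14‑OH free), via dilithio enediolate 15 (not isolated)
Conditions: 14 (2.2 equiv), LDA (4.5 equiv), THF, −78 to −40 °C; then 10, −78 °C; H2O
Reagents that add atoms: none
Why: In this lithium aldol addition the aldehyde approaches the cyclic enediolate anti to the C17 methyl (sets C8) through a closed Zimmerman–Traxler transition state in which the α‑oxido group, cis to the enolate oxygen, ends syn to the new hydroxyl (sets C9); the excess dianion absorbs the 14‑OH proton.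

Step 9
Reactants: 16 triol lactone
Product: 17 8,9‑O‑isopropylidene lactone
Conditions: 2,2‑dimethoxypropane, PPTS, CH2Cl2, rt
Reagents that add atoms: 2,2‑dimethoxypropane, COC(C)(C)OC
Why: Acetonide formation on the 1,2‑diol keeps O9 out of the later lactonisation and makes C7 a glyceraldehyde‑acetonide‑type carbonyl for Felkin control.

Step 10
Reactants: 17 acetonide lactone
Product: 18 C7 lactol (anomer mixture)
Conditions: DIBAL‑H (2.5 equiv), CH2Cl2, −78 °C; Rochelle salt
Reagents that add atoms: none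
Why: DIBAL reduction of the α‑alkoxy lactone stops at the lactol at −78 °C, and no other ester is present at this stage.

Step 11
Reactants: 18 lactol; 19 3‑chloro‑1‑(trimethylsilyl)propyne
Product: 21 anti‑chlorohydrin triol (7‑OH, 19‑OH, 14‑OH; 6‑Cl; TMS‑alkyne), via allenylzinc bromide 20 (not isolated)
Conditions: 19 (4 equiv), n‑BuLi, THF/Et2O, −90 °C; ZnBr2; then 18, −78 to −20 °C; H2O
Reagents that add atoms: none
Why: The chloroallenylzinc reagent adds to the open hydroxy‑aldehyde through a cyclic SE2′ transition state to give the anti chlorohydrin (C6/C7) and attacks anti to the acetonide C8–O bond (Felkin–Anh, as with glyceraldehyde acetonide), which fixes C7.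

Step 12
Reactants: 21 chlorohydrin triol
Product: 23 γ‑lactone (C19=O; O–C7; 14‑OH free), via lactol 22 (not isolated)
Conditions: TEMPO (20 mol %), PhI(OAc)2 (2.5 equiv), CH2Cl2, rt
Reagents that add atoms: none
Why: TEMPO/PhI(OAc)2 oxidises only the primary C19 alcohol, the aldehyde is captured by the 7‑OH as a five‑membered lactol and oxidised on to the lactone (oxidative lactonisation), which moves the lactone carbonyl from C7 to C19.

Step 13
Reactants: 23 lactone acetonide
Product: 24 triol ketone (8‑OH, 9‑OH, 14‑OH; C11=O)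
Conditions: TFA/H2O/THF (1:1:4), 0 °C
Reagents that add atoms: water, O
Why: Aqueous acid hydrolyses the acetonide and the dimethyl ketal, while the hindered secondary TBS ether, the lactone and the silylalkyne survive.

Step 14
Reactants: 24 triol ketone
Product: 25 9,14‑diacetate (tertiary 8‑OH free)
Conditions: Ac2O, pyridine, DMAP (cat.), CH2Cl2, 0 °C to rt
Reagents that add atoms: acetic anhydride, CC(=O)OC(C)=O
Why: DMAP‑catalysed acetylation esterifies the two secondary alcohols and leaves the tertiary C8 hydroxyl untouched; low temperature avoids β‑elimination of the new β‑acetoxy ketone.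

Step 15
Reactants: 25 diacetate
Product: 28 oxepane anomeric acetate (C3‑OAc trans to C2‑OTBS; TMS‑alkyne), via aldehyde 26 (not isolated), via lactol 27 (not isolated)
Conditions: O3, CH2Cl2, −78 °C; PPh3; then Ac2O, pyridine, DMAP, 0 °C
Reagents that add atoms: ozone, [O-][O+]=O; acetic anhydride, CC(=O)OC(C)=O
Why: Ozonolysis of the vinyl group (alkyne inert) gives the α‑silyloxy aldehyde, whose only free hydroxyl (8‑OH, held gauche by the trans‑disubstituted cyclohexane) closes the seven‑membered lactol, and acetylation traps it as the 1,2‑trans anomeric acetate.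

Step 16
Reactants: 28 silylalkyne
Product: 29 terminal alkyne (oxepane acetal with spiro‑lactone and 6‑chloro‑propargyl arm)
Conditions: AgNO3 (0.2 equiv), acetone/H2O, rt
Reagents that add atoms: none
Why: Silver‑catalysed protodesilylation of the alkynylsilane runs under near‑neutral conditions that spare the acetates, the anomeric acetate and the TBS ether.

Step 17
Reactants: 29 alkynyl oxepane acetal
Product: 31 4,8‑ether‑bridged cyclodecane diketone (C5=O, C11=O; 6‑Cl; 2‑OTBS; 3,9,14‑triacetate), via oxonium ylide 30 (not isolated)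
Conditions: BrettPhosAuNTf2 (5 mol %), 8‑methylquinoline N‑oxide (1.3 equiv, slow addition), DCE (0.005 M), rt
Reagents that add atoms: 8‑methylquinoline N‑oxide, Cc1cccc2ccc[n+]([O-])c12
Why: Proposed new method: gold(I)‑catalysed N‑oxide oxidation of the terminal alkyne (oxygen delivered to internal C5) gives an α‑oxo gold carbene at C4 that the acetal oxygen O8 captures through a six‑membered ring, and the oxonium ylide then ionises at the anomeric C3–O8 bond (acyloxy‑stabilised oxocarbenium/gold enolate pair) and recombines at carbon, a non‑pericyclic Stevens [1,2]‑shift that expands the seven‑membered acetal to the ether‑bridged ten‑membered ring, forming C3–C4 with retention at C3 (tight pair, attack anti to the C2 silyloxy group) while C4 is fixed by the bridged geometry; the closest known reactions are Cu/Rh diazoketone oxonium‑ylide [1,2]‑shifts of cyclic acetals to ether‑bridged seven‑ and eight‑membered carbocycles and gold α‑oxo carbene/oxonium‑ylide rearrangements.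

Step 18
Reactants: 31 diketone
Product: 32 5(16),11(20)‑bis‑methylene compound
Conditions: Tebbe reagent (3 equiv), pyridine, THF/toluene, −40 to 0 °C
Reagents that add atoms: Tebbe reagent, C[Al-]1(C)C[Ti]([Cl+]1)(C1C=CC=C1)C1C=CC=C1
Why: Tebbe methylenation converts both ketones (much more reactive than the acetates and lactone at low temperature) under non‑basic conditions that avoid β‑elimination of the α‑chloro‑β‑acyloxy ketone.

Step 19
Reactants: 32 bis‑methylene silyl ether
Product: 33 C2 alcohol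
Conditions: HF·pyridine, pyridine, THF, 0 °C to rt
Reagents that add atoms: none
Why: Buffered fluoride desilylation frees the C2 hydroxyl without acetyl migration and leaves the allylic chloride, acetates and lactone intact.

Step 20
Reactants: 33 diene alcohol
Product: 34 target CNP0270816.1
Conditions: mCPBA, NaHCO3, CH2Cl2, 0 °C
Reagents that add atoms: m‑chloroperbenzoic acid, OOC(=O)c1cccc(Cl)c1
Why: Prilezhaev epoxidation is chemoselective for the C11 exocyclic alkene (the C5 methylene is deactivated by the allylic chloride and ether oxygen) and occurs anti to the axial C1 methyl, placing the epoxide oxygen α as in the target.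

**Compound list**
1 | o‑cresol (2‑methylphenol) | Cc1ccccc1O | starting material
2 | 4,4‑dimethoxy‑2‑methylcyclohexa‑2,5‑dien‑1‑one | CC1=CC(OC)(OC)C=CC1=O | intermediate
3 | 4,4‑dimethoxy‑2‑methylcyclohex‑2‑en‑1‑one | CC1=CC(OC)(OC)CCC1=O | intermediate
4 | (2‑methylprop‑1‑en‑1‑yl)magnesium bromide | CC(C)=C[Mg]Br | starting material
5 | acrolein (prop‑2‑enal) | C=CC=O | starting material
6 | bromomagnesium enolate of (3R)‑4,4‑dimethoxy‑2‑methyl‑3‑(2‑methylprop‑1‑enyl)cyclohexanone | CC(C)=C[C@@H]1C(C)=C(O[Mg]Br)CCC1(OC)OC | intermediate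
7 | bromomagnesium aldolate (O–MgBr form of the acrolein aldol; configuration as in 8) | CC(C)=C[C@@H]1[C@@](C)([C@@H](O[Mg]Br)C=C)C(=O)CCC1(OC)OC | intermediate
8 | (2S,3R)‑2‑[(1S)‑1‑(tert‑butyldimethylsilyloxy)prop‑2‑en‑1‑yl]‑4,4‑dimethoxy‑2‑methyl‑3‑(2‑methylprop‑1‑en‑1‑yl)cyclohexan‑1‑one | CC(C)=C[C@@H]1[C@@](C)([C@@H](O[Si](C)(C)C(C)(C)C)C=C)C(=O)CCC1(OC)OC | intermediate
9 | (1S,2R,3R)‑cyclohexan‑1‑ol from 8 (axial 14‑OH trans to the ring methyl) | CC(C)=C[C@@H]1[C@@](C)([C@@H](O[Si](C)(C)C(C)(C)C)C=C)[C@@H](O)CCC1(OC)OC | intermediate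
10 | C9 aldehyde (9 with the 2‑methylpropenyl group replaced by CHO) | O=C[C@@H]1[C@@](C)([C@@H](O[Si](C)(C)C(C)(C)C)C=C)[C@@H](O)CCC1(OC)OC | intermediate
11 | 4‑methylfuran‑2(5H)‑one | CC1=CC(=O)OC1 | starting material
12 | (R)‑4‑methyldihydrofuran‑2(3H)‑one | C[C@@H]1CC(=O)OC1 | intermediate
13 | lithium enolate of 12 | C[C@@H]1C=C(O[Li])OC1 | intermediate
14 | (3R,4S)‑3‑hydroxy‑4‑methyldihydrofuran‑2(3H)‑one | C[C@@H]1[C@@H](O)C(=O)OC1 | intermediate
15 | dilithio enediolate of 14 | C[C@@H]1C(O[Li])=C(O[Li])OC1 | intermediate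
16 | aldol triol lactone (lactone C7=O/O–C19H2; 8‑OH tertiary, cis to C17‑Me; 9‑OH; 14‑OH; C11 dimethyl ketal; 2‑OTBS vinyl carbinol) | O=C1OC[C@H](C)[C@@]1(O)[C@@H](O)[C@@H]2[C@@](C)([C@@H](O[Si](C)(C)C(C)(C)C)C=C)[C@@H](O)CCC2(OC)OC | intermediate
17 | 8,9‑O‑isopropylidene derivative of 16 | O=C1OC[C@H](C)[C@]12OC(C)(C)O[C@H]2[C@@H]3[C@@](C)([C@@H](O[Si](C)(C)C(C)(C)C)C=C)[C@@H](O)CCC3(OC)OC | intermediate
18 | C7 lactol of 17 (anomer mixture) | OC1OC[C@H](C)[C@]12OC(C)(C)O[C@H]2[C@@H]3[C@@](C)([C@@H](O[Si](C)(C)C(C)(C)C)C=C)[C@@H](O)CCC3(OC)OC | intermediate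
19 | 3‑chloro‑1‑(trimethylsilyl)propyne | C[Si](C)(C)C#CCCl | starting material
20 | [3‑chloro‑1‑(trimethylsilyl)propa‑1,2‑dienyl]zinc bromide | C[Si](C)(C)C(=C=CCl)[Zn]Br | intermediate
21 | anti‑chlorohydrin triol (7‑OH, 6‑Cl, TMS‑alkyne; 19‑OH primary; 8,9‑acetonide; 14‑OH) | C[Si](C)(C)C#C[C@H](Cl)[C@H](O)[C@]1([C@@H](C)CO)OC(C)(C)O[C@H]1[C@@H]2[C@@](C)([C@@H](O[Si](C)(C)C(C)(C)C)C=C)[C@@H](O)CCC2(OC)OC | intermediate
22 | C19 lactol (O7–C19 ring) from 21 | C[Si](C)(C)C#C[C@H](Cl)[C@@H]1OC(O)[C@H](C)[C@]12OC(C)(C)O[C@H]2[C@@H]3[C@@](C)([C@@H](O[Si](C)(C)C(C)(C)C)C=C)[C@@H](O)CCC3(OC)OC | intermediate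
23 | transposed γ‑lactone (C19=O, O–C7; 8,9‑acetonide; 14‑OH) | C[Si](C)(C)C#C[C@H](Cl)[C@@H]1OC(=O)[C@H](C)[C@]12OC(C)(C)O[C@H]2[C@@H]3[C@@](C)([C@@H](O[Si](C)(C)C(C)(C)C)C=C)[C@@H](O)CCC3(OC)OC | intermediate
24 | triol ketone (8‑OH, 9‑OH, 14‑OH; C11=O) | C[Si](C)(C)C#C[C@H](Cl)[C@@H]1OC(=O)[C@H](C)[C@@]1(O)[C@@H](O)[C@@H]2[C@@](C)([C@@H](O[Si](C)(C)C(C)(C)C)C=C)[C@@H](O)CCC2=O | intermediate
25 | 9,14‑diacetate of 24 | C[Si](C)(C)C#C[C@H](Cl)[C@@H]1OC(=O)[C@H](C)[C@@]1(O)[C@@H](OC(C)=O)[C@@H]2[C@@](C)([C@@H](O[Si](C)(C)C(C)(C)C)C=C)[C@@H](OC(C)=O)CCC2=O | intermediate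
26 | C3 aldehyde (vinyl of 25 cleaved) | C[Si](C)(C)C#C[C@H](Cl)[C@@H]1OC(=O)[C@H](C)[C@@]1(O)[C@@H](OC(C)=O)[C@@H]2[C@@](C)([C@@H](O[Si](C)(C)C(C)(C)C)C=O)[C@@H](OC(C)=O)CCC2=O | intermediate
27 | oxepane lactol (O8–C3; anomer mixture) | C[Si](C)(C)C#C[C@H](Cl)[C@@H]1OC(=O)[C@H](C)[C@]12OC(O)[C@H](O[Si](C)(C)C(C)(C)C)[C@@]3(C)[C@@H](OC(C)=O)CCC(=O)[C@@H]3[C@@H]2OC(C)=O | intermediate
28 | oxepane anomeric acetate (C3‑OAc trans to C2‑OTBS; TMS‑alkyne) | C[Si](C)(C)C#C[C@H](Cl)[C@@H]1OC(=O)[C@H](C)[C@]12O[C@@H](OC(C)=O)[C@H](O[Si](C)(C)C(C)(C)C)[C@@]3(C)[C@@H](OC(C)=O)CCC(=O)[C@@H]3[C@@H]2OC(C)=O | intermediate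
29 | terminal alkyne (28 without SiMe3) | C#C[C@H](Cl)[C@@H]1OC(=O)[C@H](C)[C@]12O[C@@H](OC(C)=O)[C@H](O[Si](C)(C)C(C)(C)C)[C@@]3(C)[C@@H](OC(C)=O)CCC(=O)[C@@H]3[C@@H]2OC(C)=O | intermediate
30 | bicyclic oxonium ylide (O8 bonded to C3, C4, C8; carbanion at C4; drawn metal‑free) | O=C1[CH-][O+]2[C@]3([C@@H](C)C(=O)O[C@H]3[C@H]1Cl)[C@@H](OC(C)=O)[C@H]1C(=O)CC[C@H](OC(C)=O)[C@]1(C)[C@@H](O[Si](C)(C)C(C)(C)C)[C@@H]2OC(C)=O | intermediate
31 | 4,8‑ether‑bridged diketone (C5=O, C11=O; 6‑Cl; 2‑OTBS; 3,9,14‑OAc) | O=C1[C@H]2O[C@]3([C@@H](C)C(=O)O[C@H]3[C@H]1Cl)[C@@H](OC(C)=O)[C@H]1C(=O)CC[C@H](OC(C)=O)[C@]1(C)[C@@H](O[Si](C)(C)C(C)(C)C)[C@@H]2OC(C)=O | intermediate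
32 | 5(16),11(20)‑diene (2‑OTBS) | C=C1[C@H]2O[C@]3([C@@H](C)C(=O)O[C@H]3[C@H]1Cl)[C@@H](OC(C)=O)[C@H]1C(=C)CC[C@H](OC(C)=O)[C@]1(C)[C@@H](O[Si](C)(C)C(C)(C)C)[C@@H]2OC(C)=O | intermediate
33 | 5(16),11(20)‑diene 2‑alcohol | C=C1[C@H]2O[C@]3([C@@H](C)C(=O)O[C@H]3[C@H]1Cl)[C@@H](OC(C)=O)[C@H]1C(=C)CC[C@H](OC(C)=O)[C@]1(C)[C@@H](O)[C@@H]2OC(C)=O | intermediate
34 | CNP0270816.1 | C=C1[C@H]2O[C@]3([C@@H](C)C(=O)O[C@H]3[C@H]1Cl)[C@@H](OC(C)=O)[C@H]1[C@]3(CC[C@H](OC(C)=O)[C@]1(C)[C@@H](O)[C@@H]2OC(C)=O)CO3 | target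

**Totals**
Total step count: 20. Longest linear sequence: 18 steps (1–5, then 8–20); steps 6–7 make the lactone partner in parallel.

**Three steps most likely to fail**

Step 17 (new oxidative Stevens ring expansion). The risks are over‑oxidation of the carbene, O‑ instead of C‑recombination, and competing migration of C8. The fallback uses known chemistry, sets out from 29 and comes back at 31. The terminal alkyne of 29 is cleaved with RuCl3 (cat.)/NaIO4 to the α‑chloro carboxylic acid F1. F1 is converted with oxalyl chloride into the acid chloride F2 and then with diazomethane into the α‑diazoketone F3. Slow addition of F3 to Cu(hfacac)2 (5 mol %) in refluxing CH2Cl2 gives the same oxonium ylide 30 and, by the established diazoketone/cyclic‑acetal [1,2]‑shift, ketone 31.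

Step 8 (dianion aldol). The risks are poor conversion with the hindered, hydroxyl‑bearing aldehyde and low selectivity at C9.

Step 3 (asymmetric conjugate addition/aldol/silylation in one flask). The main risk is insufficient enantioselectivity at C10. The fallback sets out from 3 and comes back at 8. The same sequence run without chiral ligand (4, CuBr·SMe2 cat., then 5, then TBSOTf) gives racemic material through the mirror‑image magnesium enolate F4 and the mirror‑image magnesium aldolate F5, that is 8 together with its enantiomer, the ent‑silyl ether ketone F6. Preparative chiral‑phase SFC separates the two and returns enantiopure 8; the relative configuration is substrate‑controlled and unaffected.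

**Further compounds**
F1 | step 17 | α‑chloro carboxylic acid (alkyne of 29 cleaved to CO2H at C5) | OC(=O)[C@H](Cl)[C@@H]1OC(=O)[C@H](C)[C@]12O[C@@H](OC(C)=O)[C@H](O[Si](C)(C)C(C)(C)C)[C@@]3(C)[C@@H](OC(C)=O)CCC(=O)[C@@H]3[C@@H]2OC(C)=O
F2 | step 17 | acid chloride of F1 | ClC(=O)[C@H](Cl)[C@@H]1OC(=O)[C@H](C)[C@]12O[C@@H](OC(C)=O)[C@H](O[Si](C)(C)C(C)(C)C)[C@@]3(C)[C@@H](OC(C)=O)CCC(=O)[C@@H]3[C@@H]2OC(C)=O
F3 | step 17 | α‑diazoketone (C5=O, C4=N2) | [N-]=[N+]=CC(=O)[C@H](Cl)[C@@H]1OC(=O)[C@H](C)[C@]12O[C@@H](OC(C)=O)[C@H](O[Si](C)(C)C(C)(C)C)[C@@]3(C)[C@@H](OC(C)=O)CCC(=O)[C@@H]3[C@@H]2OC(C)=O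
F4 | step 3 | mirror image of magnesium enolate 6 | CC(C)=C[C@H]1C(C)=C(O[Mg]Br)CCC1(OC)OC
F5 | step 3 | mirror image of magnesium aldolate 7 | CC(C)=C[C@H]1[C@](C)([C@H](O[Mg]Br)C=C)C(=O)CCC1(OC)OC
F6 | step 3 | mirror image of silyl ether ketone 8 | CC(C)=C[C@H]1[C@](C)([C@H](O[Si](C)(C)C(C)(C)C)C=C)C(=O)CCC1(OC)OC
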